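Balance the left-handed substrate. Reaction to left-handed product drains it, and exchange on the racemization catalyst refills it from the right-handed substrate.

| flask | left-handed substrate | right-handed substrate | solid reagent | free catalyst | racemization catalyst | remark | time |
|---|---|---|---|---|---|---|---|
| Thursday's | 0.060 M | 0.060 M | 0.24 M | 120 µM | 49 µM | run made earlier |  |
| flask | 0.060 M | 0.060 M | 0.240 M | 60 µM | 49 µM |  | 2.5 d |

Thursday's run (percent of the left-handed substrate and right-handed substrate together charged)

| time / h | left-handed product / % | right-handed product / % |
|---|---|---|
| 1.33 | 0.6 | 0.1 |
| 2.50 | 1.8 | 1.4 |
| 4.00 | 2.8 | 1.2 |
| 5.00 | 3.7 | 2.3 |
| 6.00 | 4.7 | 2.0 |

(standard deviation of a reading: 0.5 percentage points)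

- free catalyst is single-handed; left-handed substrate and right-handed substrate are mirror images of each other, charged as a racemate, each of them at the stated concentration
- solid reagent is a solid; its amount is given per volume of the solution
- the numbers in the tables scatter by 0.5 percentage points (one standard deviation)
- at the start none of the solid reagent is in solution
- an excess is below zero if the other one leads
- no earlier run changes the charge of free catalyst; that part of a forecast is a guess

* left-handed product and right-handed product together, in percent of the left-handed substrate and right-handed substrate charged together, at 2.5 d
* excess of left-handed product over right-handed product in the product at 2.5 d
* whether the exchange between left-handed substrate and right-handed substrate keeps pace with the reaction: how far the product's excess at 2.5 d gets from its value without exchange to its value with instant exchange (above 80% keeps pace, below 20% hardly takes part, else lags behind)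

Sum the five readings of each product in Thursday's run, where products reach 6.70% of the charge, so the two substrates stand near level. The ratio of the sums is the selectivity factor s, left-handed product formed per right-handed product at equal [left-handed substrate] and [right-handed substrate]: 1.94, a reading with the scatter of its peaks. Thursday's run holds twice the free catalyst of this flask, so assume, as a guess, that the catalyst speeds both products alike. While exchange keeps the two substrates level, product forms in the ratio s, which gives an excess of 32.0%; take that as the estimate for this flask.

The forecast gives a yield of 28% and an excess of 30%, against my 32.0%, and says the exchange lags behind, since the readings “say nothing about the racemization rate”.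

The flask gives a yield of 39.6% and an excess of 30.2%, and the exchange keeps pace, getting 98% of the way.

    partner → decomposed reagent (k = 0.693 /h)
    left-handed substrate + racemization catalyst ⇌ right-handed substrate + racemization catalyst, rate k2*[racemization catalyst]*[left-handed substrate] forward; the back reaction follows from the equilibrium constant (k = 49000 /M/h)
    2 racemization catalyst ⇌ resting dimer, settled at all times (K = 25000 /M)
    partner + free catalyst + left-handed substrate → free catalyst + left-handed product (k = 39500 /M²/h)
    partner + free catalyst + right-handed substrate → free catalyst + right-handed product (k = 21100 /M²/h)
    solid reagent ⇌ partner, rate k6*(cs6 - [partner]) while solid is left; crystals form when [partner] > cs6 (solubility = 30.0 mM, k = 0.187 /h)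

The main reason the part reacted in this flask ends at 39.6% is the reaction of partner to decomposed reagent: the same flask without that step reaches 86.7%. The substrates stay close meanwhile: in this flask the right-handed substrate leads by 0.129% at 0.625 d. Carried to the neighbour with 1.5 × 10⁻⁴ M of free catalyst, s meets a product ratio of 1.86 at a yield of 65.3%, with an excess of 30.1%.

The runs were generated by integration on assumed constants; noise was put on by code.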